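**Retrosynthetic overview**
1. Ring A and the chain are bought as 1-(2,5-dimethoxyphenyl)ethan-1-one 1 and methyl hexadecanoate 2; ring B (the pyranone) is the only ring made and is closed last.
2. C3–C4 bond: crossed Claisen condensation of 1 with 2 (through sodium enolate 3 and sodium diketonate 4) gives 1,3-diketone 5.
3. Stereocenter: chelation-controlled asymmetric hydrogenation of the alkyl ketone of 5 gives the (R)-carbinol 6 before any ring closure.
4. Key disconnection: the aryl C8a–O1 bond, not C2–O1. Oxidation of 6 to acylquinone 7, intramolecular oxa-Michael addition of the carbinol oxygen to quinone C3 and re-aromatization mirror the presumed biosynthetic closure of a 2-(3-hydroxyacyl)hydroquinone.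
5. Excess oxidant funnels the cyclized material to quinone 8; dithionite work-up gives target 9.

Assumption: the biosynthetic ring closure is taken to be conjugate addition of the side-chain 3-hydroxyl to C3 of a 2-acyl-1,4-benzoquinone, which accounts for the 5,8-dihydroxy pattern; C2 of the target is R.

**Route**

Step 1
Reactants: 1 1-(2,5-dimethoxyphenyl)ethan-1-one (2',5'-dimethoxyacetophenone); 2 methyl hexadecanoate (methyl palmitate)
Product: 5 1-(2,5-dimethoxyphenyl)octadecane-1,3-dione, via sodium enolate 3 (not isolated), via sodium diketonate 4 (not isolated)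
Conditions: NaH (2.5 equiv), 2 (1.3 equiv), THF, reflux, slow addition of 1; then 1 M HCl, 0 °C
Reagents that add atoms: none
Why: Crossed Claisen condensation in which the aryl methyl ketone is the more acidic partner, and irreversible deprotonation of the product to diketonate 4 drives the equilibrium; no stereocenter is formed.

Step 2
Reactants: 5 1-(2,5-dimethoxyphenyl)octadecane-1,3-dione
Product: 6 (3R)-1-(2,5-dimethoxyphenyl)-3-hydroxyoctadecan-1-one
Conditions: H2 (80 atm), RuCl2[(R)-BINAP] (1 mol%), MeOH/CH2Cl2 4:1, 50 °C, 24 h; recrystallization from hexane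
Reagents that add atoms: none
Why: Noyori asymmetric hydrogenation of a β-diketone, in which the substrate chelates divalent ruthenium through both carbonyl oxygens and hydride goes to the more electrophilic alkyl ketone on the face selected by (R)-BINAP (the sense that gives (R)-3-hydroxy esters from β-keto esters), while the conjugated, ortho-substituted aryl ketone serves only as the directing group, so C3 is set as R.

Step 3
Reactants: 6 (3R)-1-(2,5-dimethoxyphenyl)-3-hydroxyoctadecan-1-one
Product: 9 (2R)-5,8-dihydroxy-2-pentadecylchroman-4-one, via acylquinone 7 (not isolated), via chromanetrione 8 (not isolated)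
Conditions: (NH4)2Ce(NO3)6 (4.5 equiv), MeCN/H2O 4:1, 0 °C to rt, 1 h; then aq. Na2S2O4, EtOAc, rt
Reagents that add atoms: water, O
Why: Proposed new method: tetravalent cerium oxidatively demethylates the 1,4-dimethoxyarene (quinone oxygens from water) to 2-acyl-1,4-benzoquinone 7, whose C3 is the β-carbon of two enone systems, so the tethered (R)-carbinol oxygen adds 6-endo (intramolecular oxa-Michael) and enolization re-aromatizes to the chromanone hydroquinone; the excess oxidant takes this on to quinone 8 (which also prevents redox exchange between 7 and the product from stranding half of the material) and dithionite returns it to 9, with no bond to the stereocenter broken so R is retained; the closest known reactions are oxidative demethylation of dimethoxyarenes to acylquinones with (NH4)2Ce(NO3)6, C3-selective nucleophile addition to 2-acyl-1,4-benzoquinones and the flavanone-type 6-endo oxa-Michael closure.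

**Compound list**
1 | 1-(2,5-dimethoxyphenyl)ethan-1-one | CC(=O)c1cc(OC)ccc1OC | starting material
2 | methyl hexadecanoate | CCCCCCCCCCCCCCCC(=O)OC | starting material
3 | sodium 1-(2,5-dimethoxyphenyl)ethen-1-olate | [Na+].[O-]C(=C)c1cc(OC)ccc1OC | intermediate
4 | sodium (1Z)-1-(2,5-dimethoxyphenyl)-3-oxooctadec-1-en-1-olate | [Na+].CCCCCCCCCCCCCCCC(=O)/C=C(\[O-])c1cc(OC)ccc1OC | intermediate
5 | 1-(2,5-dimethoxyphenyl)octadecane-1,3-dione | CCCCCCCCCCCCCCCC(=O)CC(=O)c1cc(OC)ccc1OC | intermediate
6 | (3R)-1-(2,5-dimethoxyphenyl)-3-hydroxyoctadecan-1-one | CCCCCCCCCCCCCCC[C@@H](O)CC(=O)c1cc(OC)ccc1OC | intermediate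
7 | 2-[(3R)-3-hydroxyoctadecanoyl]cyclohexa-2,5-diene-1,4-dione | CCCCCCCCCCCCCCC[C@@H](O)CC(=O)C1=CC(=O)C=CC1=O | intermediate
8 | (2R)-2-pentadecyl-2,3-dihydro-4H-chromene-4,5,8-trione | CCCCCCCCCCCCCCC[C@@H]1CC(=O)C2=C(O1)C(=O)C=CC2=O | intermediate
9 | (2R)-5,8-dihydroxy-2-pentadecyl-2,3-dihydro-4H-chromen-4-one | CCCCCCCCCCCCCCC[C@@H]1CC(=O)c2c(O)ccc(O)c2O1 | target

**Totals**
Total step count: 3. Longest linear sequence: 3.

**Steps most likely to fail**

Step 3 (highest risk). The carbinol must outcompete water for C3 of 7, and quinone 8 is a vinylogous ester that can hydrolyse in the acidic aqueous oxidant. Compounds 8 and 9 can also ring-open by retro-oxa-Michael under base, so everything is kept acidic to neutral. The fallback turns the net-oxidative conjugate addition into a redox-neutral addition–elimination on a haloquinone. It sets out from 6, which is oxidized with only 2.2 equiv (NH4)2Ce(NO3)6 at 0 °C and extracted at once as crude 7. Dry HCl in Et2O at 0 °C adds chloride at C3, the usual site for nucleophiles on acylquinones, to give (3R)-1-(2-chloro-3,6-dihydroxyphenyl)-3-hydroxyoctadecan-1-one F1. Ag2O in anhydrous CH2Cl2 oxidizes this to 2-chloro-3-[(3R)-3-hydroxyoctadecanoyl]cyclohexa-2,5-diene-1,4-dione F2, in which the carbinol displaces chloride with silver assistance. This comes back to the route at 8, which is reduced with Na2S2O4 to 9 as in step 3.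

Step 2. The diketone is largely enolized and may react slowly, and reduction may not stop cleanly at the hydroxy ketone or may start at the aryl ketone. The fallback accepts over-reduction and then re-oxidizes selectively. It sets out from 5, which is hydrogenated with the same RuCl2[(R)-BINAP] catalyst under forcing conditions (100 atm, 80 °C) to (1S,3R)-1-(2,5-dimethoxyphenyl)octadecane-1,3-diol F3. C3 is still set as R by catalyst control and the C1 configuration is irrelevant. Activated MnO2 in CH2Cl2 then oxidizes only the benzylic alcohol and comes back to the route at 6.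

Step 1. Self-condensation of 1 or of 2 can erode the crossed Claisen. The fallback makes the same C–C bond at the aldol oxidation level. It sets out from 1, which is deprotonated with LiN(i-Pr)2 in THF at −78 °C to lithium 1-(2,5-dimethoxyphenyl)ethen-1-olate F4. Commercial hexadecanal is added to give lithium 1-(2,5-dimethoxyphenyl)-1-oxooctadecan-3-olate F5, and NH4Cl quench gives racemic 1-(2,5-dimethoxyphenyl)-3-hydroxyoctadecan-1-one F6. Dess–Martin periodinane in CH2Cl2 oxidizes this and comes back to the route at 5.

**Further compounds**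
F1 | step 3 | (3R)-1-(2-chloro-3,6-dihydroxyphenyl)-3-hydroxyoctadecan-1-one | CCCCCCCCCCCCCCC[C@@H](O)CC(=O)c1c(O)ccc(O)c1Cl
F2 | step 3 | 2-chloro-3-[(3R)-3-hydroxyoctadecanoyl]cyclohexa-2,5-diene-1,4-dione | CCCCCCCCCCCCCCC[C@@H](O)CC(=O)C1=C(Cl)C(=O)C=CC1=O
F3 | step 2 | (1S,3R)-1-(2,5-dimethoxyphenyl)octadecane-1,3-diol | CCCCCCCCCCCCCCC[C@@H](O)C[C@H](O)c1cc(OC)ccc1OC
F4 | step 1 | lithium 1-(2,5-dimethoxyphenyl)ethen-1-olate | [Li+].[O-]C(=C)c1cc(OC)ccc1OC
F5 | step 1 | lithium 1-(2,5-dimethoxyphenyl)-1-oxooctadecan-3-olate (racemic) | [Li+].CCCCCCCCCCCCCCCC([O-])CC(=O)c1cc(OC)ccc1OC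
F6 | step 1 | 1-(2,5-dimethoxyphenyl)-3-hydroxyoctadecan-1-one (racemic) | CCCCCCCCCCCCCCCC(O)CC(=O)c1cc(OC)ccc1OC
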